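**Retrosynthetic overview**
- Last bond: the C8–O ester, made by Mitsunobu inversion of the 7,8-cis diol with O-acetylferulic acid, then release of the phenol.
- Key new step: a nickel-catalysed reductive diene–aldehyde cyclisation closes the seven-membered ring last (C8–C9 bond), places the tetrasubstituted C1=C10 alkene and creates C8.
- The diene–aldehyde comes from a cis-2,3-disubstituted cyclopentanone by kinetic enol triflate formation, Suzuki coupling with an isopropenyl boronate and aldehyde release.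
- The five-membered ring is formed first (Stetter reaction, then aldol cyclisation); C4 and C5 are set by CBS reduction followed by hydroxyl-directed hydrogenation.
- C7, with the C8 and C11 oxygens, comes from Sharpless epoxidation of prenol and SN2 allyl opening of the epoxide.

Assumption: the target is read as (4S,5S,7S,8S) in guaiane numbering (C1/C5 ring fusion, C11 = carbinol carbon on C7, C8 = ester carbon) with an E feruloyl group; PMBO = 4-methoxybenzyloxy, TESO = triethylsilyloxy, IPr = 1,3-bis(2,6-diisopropylphenyl)imidazol-2-ylidene; tartrate, CBS catalyst, ligands and metal complexes are bought.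

**Step 1**
Reactants: 1 3-methylbut-2-en-1-ol (prenol)
Product: 2 [(2R)-3,3-dimethyloxiran-2-yl]methanol
Conditions: Ti(OiPr)4 (10 mol%), D-(−)-diethyl tartrate (12 mol%), t-BuOOH, 4 Å MS, CH2Cl2, −20 °C
Reagents that add atoms: tert-butyl hydroperoxide, CC(C)(C)OO
Why: Katsuki–Sharpless asymmetric epoxidation of an allylic alcohol; the D-tartrate catalyst gives the 2R epoxide (the L-ester gives 2S), and this carbon becomes C7.

**Step 2**
Reactants: 2 [(2R)-3,3-dimethyloxiran-2-yl]methanol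
Product: 3 (3R)-2,2-dimethyl-3-(PMBO-methyl)oxirane
Conditions: NaH, 4-methoxybenzyl chloride, Bu4NI (cat.), THF, 0 °C → rt
Reagents that add atoms: 4-methoxybenzyl chloride, COc1ccc(CCl)cc1
Why: Williamson etherification of the primary alkoxide; fast O-alkylation at 0 °C leaves the epoxide stereocentre untouched and removes the free alkoxide that could cause Payne rearrangement in the next step.

**Step 3**
Reactants: 3 (3R)-2,2-dimethyl-3-(PMBO-methyl)oxirane; 4 allylmagnesium chloride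
Product: 5 (3S)-2-methyl-3-(PMBO-methyl)hex-5-en-2-ol
Conditions: CuI (10 mol%), THF, −40 → 0 °C; then H2O
Reagents that add atoms: none
Why: Copper-catalysed Grignard opening of the epoxide; SN2 attack at the secondary carbon (the other is fully substituted) with inversion sets (S)-C7, frees the C11 tertiary alcohol and attaches the C6–C5–C1 allyl chain.

**Step 4**
Reactants: 5 (3S)-2-methyl-3-(PMBO-methyl)hex-5-en-2-ol
Product: 6 (3S)-2-methyl-3-(PMBO-methyl)-2-(TESO)hex-5-ene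
Conditions: Et3SiOTf, 2,6-lutidine, CH2Cl2, −78 → 0 °C
Reagents that add atoms: triethylsilyl trifluoromethanesulfonate, CC[Si](CC)(CC)OS(=O)(=O)C(F)(F)F
Why: Silyl triflate silylation of a hindered tertiary alcohol; no stereocentre is involved.

**Step 5**
Reactants: 6 (3S)-2-methyl-3-(PMBO-methyl)-2-(TESO)hex-5-ene
Product: 8 (4S)-5-methyl-4-(PMBO-methyl)-5-(TESO)hexan-1-ol, via alkylborane 7 (not isolated)
Conditions: 9-BBN, THF, 0 °C → rt; then NaOH, H2O2, H2O, 0 °C
Reagents that add atoms: 9-borabicyclo[3.3.1]nonane, B1C2CCCC1CCC2; hydrogen peroxide, OO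
Why: Anti-Markovnikov hydroboration–oxidation of the terminal alkene with a bulky borane gives the primary alcohol at C1.

**Step 6**
Reactants: 8 (4S)-5-methyl-4-(PMBO-methyl)-5-(TESO)hexan-1-ol
Product: 9 (4S)-5-methyl-4-(PMBO-methyl)-5-(TESO)hexanal
Conditions: Dess–Martin periodinane, pyridine, CH2Cl2, 0 °C → rt
Reagents that add atoms: none
Why: Dess–Martin oxidation stops cleanly at the aldehyde.

**Step 7**
Reactants: 9 (4S)-5-methyl-4-(PMBO-methyl)-5-(TESO)hexanal; 10 but-3-en-2-one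
Product: 11 (8S)-9-methyl-8-(PMBO-methyl)-9-(TESO)decane-2,5-dione
Conditions: 3-benzyl-5-(2-hydroxyethyl)-4-methylthiazolium chloride (20 mol%), Et3N, EtOH, 75 °C
Reagents that add atoms: none
Why: Stetter reaction; thiazolium umpolung makes the aldehyde an acyl anion equivalent that adds 1,4 to the enone and gives the 1,4-diketone (C1–C4 and C15).

**Step 8**
Reactants: 11 (8S)-9-methyl-8-(PMBO-methyl)-9-(TESO)decane-2,5-dione
Product: 12 3-methyl-2-[(2S)-3-methyl-2-(PMBO-methyl)-3-(TESO)butyl]cyclopent-2-en-1-one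
Conditions: KOH, EtOH/H2O, 60 °C
Reagents that add atoms: none
Why: Intramolecular aldol condensation of a 1,4-diketone (jasmone-type cyclisation) gives the more substituted 2-alkyl-3-methylcyclopentenone and forms the five-membered ring.

**Step 9**
Reactants: 12 3-methyl-2-[(2S)-3-methyl-2-(PMBO-methyl)-3-(TESO)butyl]cyclopent-2-en-1-one
Product: 13 (1S)-3-methyl-2-[(2S)-3-methyl-2-(PMBO-methyl)-3-(TESO)butyl]cyclopent-2-en-1-ol
Conditions: (R)-2-methyl-CBS-oxazaborolidine (20 mol%), BH3·SMe2, THF, −20 °C; then MeOH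
Reagents that add atoms: none
Why: Corey–Bakshi–Shibata reduction; the substituted alkenyl arm acts as the large group, so the (R)-catalyst gives the (S)-allylic alcohol under catalyst control.

**Step 10**
Reactants: 13 (1S)-3-methyl-2-[(2S)-3-methyl-2-(PMBO-methyl)-3-(TESO)butyl]cyclopent-2-en-1-ol
Product: 14 (1S,2S,3S)-3-methyl-2-[(2S)-3-methyl-2-(PMBO-methyl)-3-(TESO)butyl]cyclopentan-1-ol
Conditions: [Ir(cod)(PCy3)(py)]PF6 (5 mol%), H2 (1 atm), CH2Cl2, rt
Reagents that add atoms: none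
Why: Hydroxyl-directed hydrogenation; the cationic iridium catalyst adds H2 to the tetrasubstituted alkene from the OH face, so the C4 methyl and the C5 side chain end up cis to each other (4S,5S).

**Step 11**
Reactants: 14 (1S,2S,3S)-3-methyl-2-[(2S)-3-methyl-2-(PMBO-methyl)-3-(TESO)butyl]cyclopentan-1-ol
Product: 15 (2S,3S)-3-methyl-2-[(2S)-3-methyl-2-(PMBO-methyl)-3-(TESO)butyl]cyclopentan-1-one
Conditions: Dess–Martin periodinane, pyridine, CH2Cl2, 0 °C
Reagents that add atoms: none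
Why: Buffered Dess–Martin oxidation gives the cis-2,3-disubstituted cyclopentanone under near-neutral conditions that do not epimerise C5.

**Step 12**
Reactants: 15 (2S,3S)-3-methyl-2-[(2S)-3-methyl-2-(PMBO-methyl)-3-(TESO)butyl]cyclopentan-1-one
Product: 17 (4S,5S)-4-methyl-5-[(2S)-3-methyl-2-(PMBO-methyl)-3-(TESO)butyl]cyclopent-1-en-1-yl triflate, via lithium enolate 16 (not isolated)
Conditions: LiN(iPr)2, THF, −78 °C (ketone added to base); then PhNTf2, −78 → 0 °C
Reagents that add atoms: lithium diisopropylamide, CC(C)N([Li])C(C)C; N-phenylbis(trifluoromethanesulfonimide), O=S(=O)(N(c1ccccc1)S(=O)(=O)C(F)(F)F)C(F)(F)F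
Why: Kinetic enolate formation at the unsubstituted α-CH2 (C2) followed by O-triflation; C5 becomes a non-epimerisable allylic centre.

**Step 13**
Reactants: 17 (4S,5S)-4-methyl-5-[(2S)-3-methyl-2-(PMBO-methyl)-3-(TESO)butyl]cyclopent-1-en-1-yl triflate
Product: 18 (4S,5S)-5-[(2S)-2-(hydroxymethyl)-3-methyl-3-(TESO)butyl]-4-methylcyclopent-1-en-1-yl triflate
Conditions: DDQ, CH2Cl2/pH 7 buffer, 0 °C
Reagents that add atoms: none
Why: Oxidative cleavage of the 4-methoxybenzyl ether; the silyl ether and vinyl triflate are inert, and the step is run before the DDQ-sensitive diene exists.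

**Step 14**
Reactants: 18 (4S,5S)-5-[(2S)-2-(hydroxymethyl)-3-methyl-3-(TESO)butyl]-4-methylcyclopent-1-en-1-yl triflate; 19 4,4,5,5-tetramethyl-2-(prop-1-en-2-yl)-1,3,2-dioxaborolane
Product: 20 (2S)-3-methyl-2-{[(1S,5S)-5-methyl-2-(prop-1-en-2-yl)cyclopent-2-en-1-yl]methyl}-3-(TESO)butan-1-ol
Conditions: Pd(PPh3)4 (5 mol%), K3PO4, 1,4-dioxane/H2O, 60 °C
Reagents that add atoms: none
Why: Suzuki–Miyaura coupling of the vinyl triflate with the alkenyl boronate gives the 2-substituted 1,3-diene (C9=C10–C1=C2); the free primary alcohol is tolerated.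

**Step 15**
Reactants: 20 (2S)-3-methyl-2-{[(1S,5S)-5-methyl-2-(prop-1-en-2-yl)cyclopent-2-en-1-yl]methyl}-3-(TESO)butan-1-ol
Product: 21 (2R)-3-methyl-2-{[(1S,5S)-5-methyl-2-(prop-1-en-2-yl)cyclopent-2-en-1-yl]methyl}-3-(TESO)butanal
Conditions: Dess–Martin periodinane, pyridine, CH2Cl2, 0 °C
Reagents that add atoms: none
Why: Buffered Dess–Martin oxidation gives the α-branched C8 aldehyde without epimerising C7 or touching the diene (the descriptor changes to R only because the CIP priorities change).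

**Step 16**
Reactants: 21 (2R)-3-methyl-2-{[(1S,5S)-5-methyl-2-(prop-1-en-2-yl)cyclopent-2-en-1-yl]methyl}-3-(TESO)butanal
Product: 22 (3S,3aS,5S,6R)-3,8-dimethyl-6-(TESO)-5-[2-(TESO)propan-2-yl]-1,2,3,3a,4,5,6,7-octahydroazulene
Conditions: Ni(cod)2 (10 mol%), IPr (10 mol%), Et3SiH (3 equiv), THF (0.01 M), rt
Reagents that add atoms: triethylsilane, CC[SiH](CC)CC
Why: Proposed new method: zerovalent nickel with a bulky N-heterocyclic carbene couples the unsubstituted diene terminus C9 with the aldehyde carbon C8 by oxidative cyclisation to an allylnickel alkoxide, Si–H σ-bond metathesis then gives the silyl ether and an allylnickel hydride, and C–H reductive elimination at the less hindered allyl terminus C2 (not the fully substituted C10) leaves the tetrasubstituted C1=C10 alkene inside the new seven-membered ring; because the oxygen stays bound to nickel on the allyl face, the chair-like transition state with the C7 group equatorial places the C8–O bond axial and cis to it (Felkin sense, 8R); the closest known reaction type is the nickel-catalysed reductive coupling of 1,3-dienes with aldehydes and silanes (intermolecular, or exo-mode cyclisation) together with nickel/carbene aldehyde–alkyne reductive macrocyclisation, neither shown for endo-mode closure on a 2,3-disubstituted diene to a tetrasubstituted cycloheptene.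

**Step 17**
Reactants: 22 (3S,3aS,5S,6R)-3,8-dimethyl-6-(TESO)-5-[2-(TESO)propan-2-yl]-1,2,3,3a,4,5,6,7-octahydroazulene
Product: 23 (3S,3aS,5S,6R)-5-(2-hydroxypropan-2-yl)-3,8-dimethyl-1,2,3,3a,4,5,6,7-octahydroazulen-6-ol
Conditions: Bu4NF, THF, 45 °C
Reagents that add atoms: none
Why: Fluoride desilylation of both silyl ethers; no stereocentre is touched.

**Step 18**
Reactants: 24 (E)-3-(4-hydroxy-3-methoxyphenyl)prop-2-enoic acid (ferulic acid)
Product: 25 (E)-3-(4-acetoxy-3-methoxyphenyl)prop-2-enoic acid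
Conditions: Ac2O, pyridine, rt; then H2O
Reagents that add atoms: acetic anhydride, CC(=O)OC(C)=O
Why: Phenol acetylation (any mixed anhydride at the acid is hydrolysed on work-up) masks the phenol, which would otherwise compete as a Mitsunobu nucleophile.

**Step 19**
Reactants: 23 (3S,3aS,5S,6R)-5-(2-hydroxypropan-2-yl)-3,8-dimethyl-1,2,3,3a,4,5,6,7-octahydroazulen-6-ol; 25 (E)-3-(4-acetoxy-3-methoxyphenyl)prop-2-enoic acid
Product: 26 (3S,3aS,5S,6S)-5-(2-hydroxypropan-2-yl)-3,8-dimethyl-1,2,3,3a,4,5,6,7-octahydroazulen-6-yl (E)-3-(4-acetoxy-3-methoxyphenyl)prop-2-enoate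
Conditions: PPh3, DIAD, THF, 0 °C → rt
Reagents that add atoms: none
Why: Mitsunobu esterification; the axial secondary C8 alcohol is activated as its oxyphosphonium ion and displaced by the carboxylate with inversion (8R to 8S, ester trans to the C7 group), while the tertiary alcohol does not react.

**Step 20**
Reactants: 26 (3S,3aS,5S,6S)-5-(2-hydroxypropan-2-yl)-3,8-dimethyl-1,2,3,3a,4,5,6,7-octahydroazulen-6-yl (E)-3-(4-acetoxy-3-methoxyphenyl)prop-2-enoate
Product: 27 (3S,3aS,5S,6S)-5-(2-hydroxypropan-2-yl)-3,8-dimethyl-1,2,3,3a,4,5,6,7-octahydroazulen-6-yl (E)-3-(4-hydroxy-3-methoxyphenyl)prop-2-enoate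
Conditions: pyrrolidine, CH2Cl2, 0 °C
Reagents that add atoms: none
Why: Chemoselective aminolysis of the aryl acetate, which is far more electrophilic than the hindered cinnamate ester, frees the phenol and gives the target.

**Compound list**
1 | 3-methylbut-2-en-1-ol (prenol) | CC(C)=CCO | starting material
2 | [(2R)-3,3-dimethyloxiran-2-yl]methanol | OC[C@H]1OC1(C)C | intermediate
3 | (3R)-2,2-dimethyl-3-(PMBO-methyl)oxirane | COc1ccc(COC[C@H]2OC2(C)C)cc1 | intermediate
4 | allylmagnesium chloride | C=CC[Mg]Cl | starting material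
5 | (3S)-2-methyl-3-(PMBO-methyl)hex-5-en-2-ol | COc1ccc(COC[C@H](CC=C)C(C)(C)O)cc1 | intermediate
6 | (3S)-2-methyl-3-(PMBO-methyl)-2-(TESO)hex-5-ene | COc1ccc(COC[C@H](CC=C)C(C)(C)O[Si](CC)(CC)CC)cc1 | intermediate
7 | 9-[(4S)-5-methyl-4-(PMBO-methyl)-5-(TESO)hexyl]-9-borabicyclo[3.3.1]nonane | COc1ccc(COC[C@H](CCCB2C3CCCC2CCC3)C(C)(C)O[Si](CC)(CC)CC)cc1 | intermediate
8 | (4S)-5-methyl-4-(PMBO-methyl)-5-(TESO)hexan-1-ol | COc1ccc(COC[C@H](CCCO)C(C)(C)O[Si](CC)(CC)CC)cc1 | intermediate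
9 | (4S)-5-methyl-4-(PMBO-methyl)-5-(TESO)hexanal | COc1ccc(COC[C@H](CCC=O)C(C)(C)O[Si](CC)(CC)CC)cc1 | intermediate
10 | but-3-en-2-one (methyl vinyl ketone) | CC(=O)C=C | starting material
11 | (8S)-9-methyl-8-(PMBO-methyl)-9-(TESO)decane-2,5-dione | COc1ccc(COC[C@H](CCC(=O)CCC(C)=O)C(C)(C)O[Si](CC)(CC)CC)cc1 | intermediate
12 | 3-methyl-2-[(2S)-3-methyl-2-(PMBO-methyl)-3-(TESO)butyl]cyclopent-2-en-1-one | CC1=C(C[C@@H](COCc2ccc(OC)cc2)C(C)(C)O[Si](CC)(CC)CC)C(=O)CC1 | intermediate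
13 | (1S)-3-methyl-2-[(2S)-3-methyl-2-(PMBO-methyl)-3-(TESO)butyl]cyclopent-2-en-1-ol | CC1=C(C[C@@H](COCc2ccc(OC)cc2)C(C)(C)O[Si](CC)(CC)CC)[C@@H](O)CC1 | intermediate
14 | (1S,2S,3S)-3-methyl-2-[(2S)-3-methyl-2-(PMBO-methyl)-3-(TESO)butyl]cyclopentan-1-ol | C[C@H]1CC[C@H](O)[C@H]1C[C@@H](COCc2ccc(OC)cc2)C(C)(C)O[Si](CC)(CC)CC | intermediate
15 | (2S,3S)-3-methyl-2-[(2S)-3-methyl-2-(PMBO-methyl)-3-(TESO)butyl]cyclopentan-1-one | C[C@H]1CCC(=O)[C@H]1C[C@@H](COCc2ccc(OC)cc2)C(C)(C)O[Si](CC)(CC)CC | intermediate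
16 | lithium (4S,5S)-4-methyl-5-[(2S)-3-methyl-2-(PMBO-methyl)-3-(TESO)butyl]cyclopent-1-en-1-olate | C[C@H]1CC=C(O[Li])[C@H]1C[C@@H](COCc2ccc(OC)cc2)C(C)(C)O[Si](CC)(CC)CC | intermediate
17 | (4S,5S)-4-methyl-5-[(2S)-3-methyl-2-(PMBO-methyl)-3-(TESO)butyl]cyclopent-1-en-1-yl triflate | C[C@H]1CC=C(OS(=O)(=O)C(F)(F)F)[C@H]1C[C@@H](COCc2ccc(OC)cc2)C(C)(C)O[Si](CC)(CC)CC | intermediate
18 | (4S,5S)-5-[(2S)-2-(hydroxymethyl)-3-methyl-3-(TESO)butyl]-4-methylcyclopent-1-en-1-yl triflate | C[C@H]1CC=C(OS(=O)(=O)C(F)(F)F)[C@H]1C[C@@H](CO)C(C)(C)O[Si](CC)(CC)CC | intermediate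
19 | 4,4,5,5-tetramethyl-2-(prop-1-en-2-yl)-1,3,2-dioxaborolane | CC(=C)B1OC(C)(C)C(C)(C)O1 | starting material
20 | (2S)-3-methyl-2-{[(1S,5S)-5-methyl-2-(prop-1-en-2-yl)cyclopent-2-en-1-yl]methyl}-3-(TESO)butan-1-ol | C[C@H]1CC=C(C(C)=C)[C@H]1C[C@@H](CO)C(C)(C)O[Si](CC)(CC)CC | intermediate
21 | (2R)-3-methyl-2-{[(1S,5S)-5-methyl-2-(prop-1-en-2-yl)cyclopent-2-en-1-yl]methyl}-3-(TESO)butanal | C[C@H]1CC=C(C(C)=C)[C@H]1C[C@@H](C=O)C(C)(C)O[Si](CC)(CC)CC | intermediate
22 | (3S,3aS,5S,6R)-3,8-dimethyl-6-(TESO)-5-[2-(TESO)propan-2-yl]-1,2,3,3a,4,5,6,7-octahydroazulene | CC[Si](CC)(CC)O[C@@H]1CC(C)=C2CC[C@H](C)[C@@H]2C[C@@H]1C(C)(C)O[Si](CC)(CC)CC | intermediate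
23 | (3S,3aS,5S,6R)-5-(2-hydroxypropan-2-yl)-3,8-dimethyl-1,2,3,3a,4,5,6,7-octahydroazulen-6-ol | O[C@@H]1CC(C)=C2CC[C@H](C)[C@@H]2C[C@@H]1C(C)(C)O | intermediate
24 | (E)-3-(4-hydroxy-3-methoxyphenyl)prop-2-enoic acid (ferulic acid) | COc1cc(/C=C/C(=O)O)ccc1O | starting material
25 | (E)-3-(4-acetoxy-3-methoxyphenyl)prop-2-enoic acid | COc1cc(/C=C/C(=O)O)ccc1OC(C)=O | intermediate
26 | (3S,3aS,5S,6S)-5-(2-hydroxypropan-2-yl)-3,8-dimethyl-1,2,3,3a,4,5,6,7-octahydroazulen-6-yl (E)-3-(4-acetoxy-3-methoxyphenyl)prop-2-enoate | COc1cc(/C=C/C(=O)O[C@H]2CC(C)=C3CC[C@H](C)[C@@H]3C[C@@H]2C(C)(C)O)ccc1OC(C)=O | intermediate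
27 | (3S,3aS,5S,6S)-5-(2-hydroxypropan-2-yl)-3,8-dimethyl-1,2,3,3a,4,5,6,7-octahydroazulen-6-yl (E)-3-(4-hydroxy-3-methoxyphenyl)prop-2-enoate | COc1cc(/C=C/C(=O)O[C@H]2CC(C)=C3CC[C@H](C)[C@@H]3C[C@@H]2C(C)(C)O)ccc1O | target

**Totals**
Total step count: 20. Longest linear sequence: 19 steps (steps 1–17, 19 and 20, from prenol); step 18 is a one-step side branch.

**Three steps most likely to fail**

Step 16 (the proposed new step). It may fail through nickel hydride addition to the diene, hydrogen delivery to C10 instead of C2, or diene oligomerisation. The fallback uses known chemistry, sets out from 15 and comes back at 22. DDQ in buffered CH2Cl2 removes the 4-methoxybenzyl group of 15 to give (2S,3S)-2-[(2S)-2-(hydroxymethyl)-3-methyl-3-(TESO)butyl]-3-methylcyclopentan-1-one F1. Dess–Martin oxidation gives (2R)-3-methyl-2-{[(1S,2S)-2-methyl-5-oxocyclopentyl]methyl}-3-(TESO)butanal F2. A BF3·OEt2-mediated Mukaiyama aldol addition of 2-(trimethylsilyloxy)propene at −78 °C, Felkin-selective at the α-branched aldehyde, gives (2S,3S)-2-{(2S,3R)-3-hydroxy-5-oxo-2-[2-(TESO)propan-2-yl]hexyl}-3-methylcyclopentan-1-one F3. Silylation with Et3SiOTf and 2,6-lutidine gives (2S,3S)-3-methyl-2-{(2S,3R)-5-oxo-3-(TESO)-2-[2-(TESO)propan-2-yl]hexyl}cyclopentan-1-one F4. An intramolecular McMurry coupling of the two ketones (TiCl3(DME)1.5, Zn–Cu couple, DME, reflux, slow addition) then forms the C1=C10 bond and the seven-membered ring, giving 22.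

Step 19 (Mitsunobu inversion at a hindered secondary alcohol next to the C7 branch; elimination or no reaction is possible). The fallback sets out from 23 and comes back at 26. Dess–Martin oxidation of the secondary alcohol gives (3S,3aS,5R)-5-(2-hydroxypropan-2-yl)-3,8-dimethyl-2,3,3a,4,5,7-hexahydro-1H-azulen-6-one F5. Hydroxyl-directed reduction with Me4NBH(OAc)3 in MeCN/AcOH at −20 °C delivers hydride from the C11–O-bound boron on the face of the C7 branch and gives the 7,8-trans diol (3S,3aS,5S,6S)-5-(2-hydroxypropan-2-yl)-3,8-dimethyl-1,2,3,3a,4,5,6,7-octahydroazulen-6-ol F6. Acylation of the secondary alcohol with 25 (EDC·HCl, DMAP, CH2Cl2), with retention, gives 26. This sequence also corrects a mixed or opposite C8 configuration from step 16.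

Step 12 (kinetic enol triflate from an epimerisable cis-ketone; wrong regiochemistry or C5 epimerisation is possible). The fallback sets out from 15 and comes back at 20. Condensation of 15 with 2,4,6-triisopropylbenzenesulfonyl hydrazide gives the 2,4,6-triisopropylbenzenesulfonyl hydrazone of 15 F7. A Shapiro reaction (n-BuLi, 2.2 equiv, THF, −78 → 0 °C), which deprotonates only the CH2 side, followed by an I2 quench gives the vinyl iodide (3S)-3-{[(1S,5S)-2-iodo-5-methylcyclopent-2-en-1-yl]methyl}-2-methyl-4-(PMBO)-2-(TESO)butane F8. DDQ gives (2S)-2-{[(1S,5S)-2-iodo-5-methylcyclopent-2-en-1-yl]methyl}-3-methyl-3-(TESO)butan-1-ol F9. Suzuki coupling of F9 with 19 (Pd(PPh3)4, K3PO4) gives 20.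

**Further compounds**
F1 | step 16 | (2S,3S)-2-[(2S)-2-(hydroxymethyl)-3-methyl-3-(TESO)butyl]-3-methylcyclopentan-1-one | C[C@H]1CCC(=O)[C@H]1C[C@@H](CO)C(C)(C)O[Si](CC)(CC)CC
F2 | step 16 | (2R)-3-methyl-2-{[(1S,2S)-2-methyl-5-oxocyclopentyl]methyl}-3-(TESO)butanal | C[C@H]1CCC(=O)[C@H]1C[C@@H](C=O)C(C)(C)O[Si](CC)(CC)CC
F3 | step 16 | (2S,3S)-2-{(2S,3R)-3-hydroxy-5-oxo-2-[2-(TESO)propan-2-yl]hexyl}-3-methylcyclopentan-1-one | C[C@H]1CCC(=O)[C@H]1C[C@@H]([C@H](O)CC(C)=O)C(C)(C)O[Si](CC)(CC)CC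
F4 | step 16 | (2S,3S)-3-methyl-2-{(2S,3R)-5-oxo-3-(TESO)-2-[2-(TESO)propan-2-yl]hexyl}cyclopentan-1-one | C[C@H]1CCC(=O)[C@H]1C[C@@H]([C@H](O[Si](CC)(CC)CC)CC(C)=O)C(C)(C)O[Si](CC)(CC)CC
F5 | step 19 | (3S,3aS,5R)-5-(2-hydroxypropan-2-yl)-3,8-dimethyl-2,3,3a,4,5,7-hexahydro-1H-azulen-6-one | O=C1CC(C)=C2CC[C@H](C)[C@@H]2C[C@@H]1C(C)(C)O
F6 | step 19 | (3S,3aS,5S,6S)-5-(2-hydroxypropan-2-yl)-3,8-dimethyl-1,2,3,3a,4,5,6,7-octahydroazulen-6-ol | O[C@H]1CC(C)=C2CC[C@H](C)[C@@H]2C[C@@H]1C(C)(C)O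
F7 | step 12 | 2,4,6-triisopropylbenzenesulfonyl hydrazone of 15 | C[C@H]1CCC(=NNS(=O)(=O)c2c(C(C)C)cc(C(C)C)cc2C(C)C)[C@H]1C[C@@H](COCc2ccc(OC)cc2)C(C)(C)O[Si](CC)(CC)CC
F8 | step 12 | (3S)-3-{[(1S,5S)-2-iodo-5-methylcyclopent-2-en-1-yl]methyl}-2-methyl-4-(PMBO)-2-(TESO)butane | C[C@H]1CC=C(I)[C@H]1C[C@@H](COCc2ccc(OC)cc2)C(C)(C)O[Si](CC)(CC)CC
F9 | step 12 | (2S)-2-{[(1S,5S)-2-iodo-5-methylcyclopent-2-en-1-yl]methyl}-3-methyl-3-(TESO)butan-1-ol | C[C@H]1CC=C(I)[C@H]1C[C@@H](CO)C(C)(C)O[Si](CC)(CC)CC
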